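## Structural features

The target 14 is a 2-arylchroman-4-one. Ring A (C4a to C8a) carries free hydroxyls at C5 and C6 and a methoxy group at C7, and is fused to the dihydropyranone ring C (O1, C2, C3, C4=O). Ring B, a 3-hydroxy-4,5-dimethoxyphenyl group, sits on C2. The only stereocentres, C2 (R; benzylic, bonded to O1 and ring B) and C3 (R; methoxy-bearing, α to the C4 ketone), are adjacent and trans. C3–H is acidic and O1 is a β-leaving group, so base can epimerise C3 or open ring C to the α-methoxychalcone. A 2,3-cis isomer would epimerise into the enantiomeric trans series, so a relative error cannot be repaired late. The 5,6-catechol para to O1 is oxidation-prone. The carbon skeleton is simple; the difficulty is absolute and relative control of the C2/C3 pair with the C3 methyl ether already in place, plus differentiation of the four oxygens on ring A. The key step uses the fact that C3 is bonded at once to the C4 carbonyl carbon, the methoxy oxygen and the carbinol carbon C2. C3 is therefore the carbene carbon of an aryl diazomethyl ketone that takes up methanol and then the ring-B aldehyde. Because O1–C2 is closed afterwards with inversion, the open-chain aldol must be the syn (2R,3S) isomer; a CIP check confirms this (same arrangement at the methoxy carbon as in 14, opposite at the carbinol carbon).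

## Logic of the disconnections

**14 to 13.** The benzyl O–C bond on ring B and the two O–CPh2 bonds on ring A are cut. All three phenols are then released in one neutral hydrogenolysis, so the base-sensitive C3 centre and the air-sensitive catechol never meet acid or base. The demand is that the cyclic benzylic C2–O1 bond and the C4 ketone survive hydrogen on palladium.

**13 to 12.** O1–C2 is cut. This opens ring C to an acyclic β-hydroxy ketone with a free phenol. The forward closure is a redox condensation with inversion at C2, so 12 must be the syn isomer, and displacement must beat elimination of the activated β-hydroxyl.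

**12 to 11.** The phenolic O–H is exchanged for O–Si. The future O1 must be masked during carbene chemistry and released without acid, base or hydrogen; a bulky silyl ether removed by buffered fluoride meets this.

**11 to 7, 9 and 10.** The C3–O(methyl) and C2–C3 bonds are cut. The molecule falls into a ring-A diazoketone, a one-carbon alcohol and a ring-B aldehyde, and both stereocentres are traced to one catalytic event. The forward step must make the carbene react with 10 rather than with its own ortho oxygens, must trap the enol with 9 before the proton shifts, and must give the syn (2R,3S) isomer.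
- An acyclic acetal ortho to the diazoketone would offer a freely rotating ether oxygen with a migrating group and an activated O–CH2–O hydrogen six atoms from the carbene. The catechol of 7 is therefore tied into a diphenylmethylene ketal, whose oxygen is held back in a five-membered ring and has no α-hydrogen.
- Ring B carries a benzyl ether so that both masks fall in the last step and no chloromethyl ether is needed.
- 10 is kept near stoichiometric, because a large excess would favour plain O–H insertion and hemiacetal formation with 9.

**7 to 5 (through 6).** The C=N2 bond is cut back to a methyl ketone. This replaces acylation of diazomethane by an acid chloride (hazardous, and poor for a 2,6-disubstituted benzoyl group) with a diazo transfer. The demand is clean enolisation and C-acylation of 5 without movement of the silyl group.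

**5 to 4 to 3.** The O–Si bond and the two ketal O–C bonds are cut. Only the vicinal hydroxyls of 3 can close a five-membered ketal, so the three phenols differentiate themselves and the remaining one is silylated.

**3 to 1 (through 2).** The aryl C3–O bond is cut. 1 is a catalogue acetophenone whose two free ring positions are equivalent and para to a hydroxyl, so a persulfate hydroxylation can give only one regioisomer. The demand is acceptable conversion without over-oxidation.

**9 to 8.** The benzyl O–C bond is cut, leaving catalogue phenol 8; 10 is bought.

## Other disconnections considered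

**Alternative 1:** The cut is a formal [4+2] retron through O1–C2 and C3–C4. The salicylaldehyde 2,3-bis(benzyloxy)-6-hydroxy-4-methoxybenzaldehyde A2 would be converted by an orthoformate ester and a chiral Brønsted acid into a methoxy-substituted ortho-quinone methide. The (E)-styrylboronate A3 would intercept it to give the 3-borylchroman A1. Oxidation of C–B to C–OH, O-methylation, oxidation of C4 to the ketone and hydrogenolysis would follow.
- In favour: ring C and both stereocentres arise in one operation. The trans relationship is inherited from the alkene geometry rather than induced by a catalyst and then inverted. The C3 oxygen is methylated before any ketone exists, so epimerisation is not an issue. No diazo compound is handled.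
- Against: a β-borylstyrene whose aryl group has a twisted para-methoxy donor is a weak 2π nucleophile. The addition is then likely to be stepwise and cationic, which puts both trans specificity and enantiocontrol in doubt. Boron is a placeholder that costs two steps. C4 must finally be oxidised from a benzylic methyl ether to the ketone beside four other electron-rich ether sites.
- Comparison: on relative stereocontrol and hazard this plan is the better one; on avoiding a base-sensitive late methylation it is the equal. Ring A poses the same oxygenation problem, so nothing is saved before the key step, and four operations instead of three follow it. The chosen plan is shorter and redox-neutral after its key step.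

**Alternative 2:** The cut is C3–C4, an acyl-anion disconnection. The racemic, configurationally labile dialdehyde A5 would be cyclised by a chiral triazolium-derived carbene. The Breslow intermediate of the ring-A formyl group attacks the α-aryloxy aldehyde, and rapid enolisation of that aldehyde allows a dynamic kinetic resolution to the dihydroflavonol A4. O-Methylation at C3 and removal of the methoxymethyl ethers would follow.
- In favour: no metal and no diazo compound. Ring C and both stereocentres form in one organocatalytic step with the ketone at the right oxidation level. Only two steps follow the key step.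
- Against: the carbene must add to a formyl group flanked by two ortho oxygens on an electron-rich ring, while the aliphatic aldehyde is more electrophilic and more accessible. Reversed umpolung (ketone and carbinol exchanged between C3 and C4) and homo-coupling are therefore real risks. A5 can enolise, lose aryloxide or oxidise on handling, and making it requires alkylating a hindered phenol with a secondary benzylic electrophile. The C3 hydroxyl must be methylated α to the ketone of a base-sensitive flavanonol, which the chosen plan avoids by bringing the methoxy group in as 10. Three methoxymethyl ethers require chloromethyl methyl ether.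
- Comparison: in step count after the key step and in hazard of the key step it is the better plan. Both plans rest on a catalyst-controlled C–C bond formation between an enol-type nucleophile and an aldehyde, so neither has an intrinsic advantage in stereocontrol. The chosen plan is judged safer in chemoselectivity and in handling of intermediates.

**Alternative 3:** The cut is C2–C3 alone. The diazoketone A7 differs from 7 only in carrying the ring-B benzyl group on the future O1 instead of silicon. With a chiral dirhodium tetracarboxylate of the N-phthaloyl amino acid type (divalent rhodium) its carbene would insert into the benzylic C–H bond of its own ether, closing ring C to the flavanone A6. C3 would then be oxygenated trans to the aryl group through the silyl enol ether (Rubottom oxidation) and methylated, and the product hydrogenolysed.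
- In favour: the step is unimolecular, so no third component competes with a proton shift. Enantioselective C–H insertion of ortho-alkoxyaryl diazoketones to chromanones is an established reaction type. The ring closes without a separate cyclisation or inversion. A7 would come from 4 by the same diazo transfer as 7.
- Against: only C2 is set. C3 arrives as a methylene group and needs three more operations; one enolises a flavanone (risk of retro-oxa-Michael opening and loss of C2 configuration) and another is a late O-methylation next to the ketone. The ether oxygen sits five atoms from the carbene carbon, so oxonium ylide formation with a [1,2]-benzyl shift to a benzofuranone competes with the six-membered insertion. The benzylic alkylating agent for ring B costs extra steps.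
- Comparison: in mechanistic simplicity of the key step it is the better plan, and in the route to ring A the equal. The chosen plan captures the same kind of carbene with external 10, which turns the oxygen affinity that threatens Alternative 3 into the bond-forming event and delivers C3 at its final oxidation level. The price is a three-component step whose selectivity is less predictable.

Key step: step 6

Assumption: the phosphoric acid TRIP, 3,3'-bis(2,4,6-triisopropylphenyl)-1,1'-binaphthyl-2,2'-diyl hydrogen phosphate, is used in step 6 as the antipode that gives the drawn configuration. Which antipode leads to the (2R,3S) series cannot be derived with certainty for this substrate, so the configuration of 11 is to be assigned on the first batch and the acid chosen accordingly.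

## Route

**Step 1**
Reactants: 1 1-(2,6-dihydroxy-4-methoxyphenyl)ethanone
Product: 3 1-(2,3,6-trihydroxy-4-methoxyphenyl)ethanone, via aryl sulfate potassium salt 2 (not isolated)
Conditions: K2S2O8, aq. NaOH, 15 °C → rt; then aq. HCl, 90 °C, N2
Reagents that add atoms: potassium peroxodisulfate, [K+].[K+].[O-]S(=O)(=O)OOS(=O)(=O)[O-]
Why: Elbs persulfate oxidation: the phenolate carbon para to a hydroxyl attacks the peroxide oxygen to give aryl sulfate 2, which acid hydrolyses; the two open ring positions are equivalent by symmetry, so one regioisomer results, and the sulfate group deactivates the ring against a second oxidation.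

**Step 2**
Reactants: 3 1-(2,3,6-trihydroxy-4-methoxyphenyl)ethanone
Product: 4 1-(5-hydroxy-7-methoxy-2,2-diphenyl-1,3-benzodioxol-4-yl)ethanone
Conditions: Ph2CCl2, Ph2O, 175 °C, N2
Reagents that add atoms: dichlorodiphenylmethane, ClC(Cl)(c1ccccc1)c1ccccc1
Why: Catechol ketalisation: only the vicinal hydroxyls can close the five-membered 1,3-benzodioxole, so the isolated, carbonyl-chelated hydroxyl stays free without a selective reagent; the ketal has no C–H next to oxygen and no migrating group, as the carbene step requires.

**Step 3**
Reactants: 4 1-(5-hydroxy-7-methoxy-2,2-diphenyl-1,3-benzodioxol-4-yl)ethanone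
Product: 5 1-[7-methoxy-2,2-diphenyl-5-(triisopropylsilyloxy)-1,3-benzodioxol-4-yl]ethanone
Conditions: iPr3SiCl, imidazole, DMF, rt → 40 °C
Reagents that add atoms: chlorotriisopropylsilane, CC(C)[Si](Cl)(C(C)C)C(C)C
Why: Standard phenol silylation; the triisopropylsilyl ether resists amide base, diazo transfer and weak acid, shields the future O1 lone pairs from the carbene, and is later removed by fluoride without touching ketal or benzyl ether.

**Step 4**
Reactants: 5 1-[7-methoxy-2,2-diphenyl-5-(triisopropylsilyloxy)-1,3-benzodioxol-4-yl]ethanone
Product: 7 2-diazo-1-[7-methoxy-2,2-diphenyl-5-(triisopropylsilyloxy)-1,3-benzodioxol-4-yl]ethanone, via trifluoroacetyl diketone 6 (not isolated)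
Conditions: LiN(SiMe3)2, THF, −78 °C; CF3CO2CH2CF3; AcOH quench; then 4-acetamidobenzenesulfonyl azide, Et3N, H2O, MeCN, rt
Reagents that add atoms: 4-acetamidobenzenesulfonyl azide, CC(=O)Nc1ccc(cc1)S(=O)(=O)N=[N+]=[N-] (diazo nitrogens); 2,2,2-trifluoroethyl trifluoroacetate, O=C(OCC(F)(F)F)C(F)(F)F (trifluoroacetyl group of 6 only)
Why: Detrifluoroacetylative diazo transfer (Danheiser procedure): the kinetic lithium enolate is C-trifluoroacetylated to the activated 1,3-diketone 6, which accepts the diazo group from the sulfonyl azide and loses the trifluoroacetyl group as an N-acylsulfonamide; this gives the terminal diazoketone without diazomethane or an acid chloride.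

**Step 5**
Reactants: 8 3-hydroxy-4,5-dimethoxybenzaldehyde
Product: 9 3-(benzyloxy)-4,5-dimethoxybenzaldehyde
Conditions: BnBr, K2CO3, DMF, rt
Reagents that add atoms: benzyl bromide, BrCc1ccccc1
Why: Williamson etherification of the phenol; benzyl is chosen so that rings A and B are unmasked together in the final hydrogenolysis and no chloromethyl ether is used.

**Step 6**
Reactants: 7 2-diazo-1-[7-methoxy-2,2-diphenyl-5-(triisopropylsilyloxy)-1,3-benzodioxol-4-yl]ethanone; 9 3-(benzyloxy)-4,5-dimethoxybenzaldehyde; 10 methanol
Product: 11 (2R,3S)-3-[3-(benzyloxy)-4,5-dimethoxyphenyl]-3-hydroxy-2-methoxy-1-[7-methoxy-2,2-diphenyl-5-(triisopropylsilyloxy)-1,3-benzodioxol-4-yl]propan-1-one (syn aldol)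
Conditions: Rh2(OAc)4 (2 mol %), TRIP (10 mol %, the antipode that leads to the 2R,3S series), 3 Å MS, CH2Cl2, 0 °C; 7 added slowly to 9 (1.5 equiv) and 10 (1.3 equiv)
Reagents that add atoms: none
Why: Rh2(OAc)4 (divalent rhodium) expels N2 from 7 to give the rhodium carbene, 10 adds through oxygen to form the oxonium ylide, and this is released as the hydrogen-bonded (Z)-α-methoxy enol; the phosphoric acid binds the enol O–H through its P=O oxygen and activates 9 through its P–OH, so that aldol addition outruns the 1,2-proton shift. The closest known reaction type is the three-component coupling of diazo carbonyl compounds, alcohols and aldehydes or imines by trapping of protic oxonium ylides under dirhodium tetracarboxylate and chiral Brønsted acid co-catalysis. No ring closes; the C3–OMe and C2–C3 bonds form. Both stereocentres arise in the same C–C bond-forming transition state: the (Z)-enol in the acid-bridged cyclic arrangement gives the syn relationship, and the 3,3'-aryl groups of the acid select the aldehyde face and so the absolute configuration (2R at the methoxy carbon, 3S at the carbinol). The step needs capture of the carbene by 10 to beat attack by the ortho oxygens, and aldol capture to beat proton transfer. The bulky silyl ether and the tied-back ketal oxygen, which has neither an α-C–H nor a migrating group, should secure the first. Slow addition of 7 to an excess of 9 with only a small excess of 10 should secure the second; 3 Å sieves exclude water without taking up 10.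

**Step 7**
Reactants: 11 (2R,3S)-3-[3-(benzyloxy)-4,5-dimethoxyphenyl]-3-hydroxy-2-methoxy-1-[7-methoxy-2,2-diphenyl-5-(triisopropylsilyloxy)-1,3-benzodioxol-4-yl]propan-1-one
Product: 12 (2R,3S)-3-[3-(benzyloxy)-4,5-dimethoxyphenyl]-3-hydroxy-1-(5-hydroxy-7-methoxy-2,2-diphenyl-1,3-benzodioxol-4-yl)-2-methoxypropan-1-one
Conditions: Bu4NF, AcOH (1:1), THF, 0 °C
Reagents that add atoms: none
Why: Fluoride cleaves the aryl silyl ether through Si–F bond formation; acetic acid buffers the phenoxide so that the β-hydroxy ketone should neither undergo retro-aldol cleavage nor epimerise at the methoxy carbon.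

**Step 8**
Reactants: 12 (2R,3S)-3-[3-(benzyloxy)-4,5-dimethoxyphenyl]-3-hydroxy-1-(5-hydroxy-7-methoxy-2,2-diphenyl-1,3-benzodioxol-4-yl)-2-methoxypropan-1-one
Product: 13 (2R,3R)-2-[3-(benzyloxy)-4,5-dimethoxyphenyl]-5,6-(diphenylmethylenedioxy)-3,7-dimethoxychroman-4-one
Conditions: PPh3, DIAD, THF, 0 °C → rt
Reagents that add atoms: none
Why: Intramolecular Mitsunobu etherification: the benzylic hydroxyl is activated as the alkoxyphosphonium ion and displaced by the chelated phenol in a 6-exo-tet SN2 closure with inversion, turning the (3S) carbinol into C2 (R) while the methoxy carbon is untouched, so the syn aldol becomes the 2,3-trans ring; this closure is an established route from α-oxygenated β-hydroxy ketones to dihydroflavonols.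

**Step 9**
Reactants: 13 (2R,3R)-2-[3-(benzyloxy)-4,5-dimethoxyphenyl]-5,6-(diphenylmethylenedioxy)-3,7-dimethoxychroman-4-one
Product: 14 (2R,3R)-5,6-dihydroxy-2-(3-hydroxy-4,5-dimethoxyphenyl)-3,7-dimethoxychroman-4-one
Conditions: H2 (1 atm), 10% Pd/C, THF–MeOH, rt
Reagents that add atoms: none
Why: Catalytic hydrogenolysis cleaves the benzyl ether and both benzylic C–O bonds of the diphenylmethylene ketal under neutral conditions, so C3 cannot epimerise and ring C cannot open; the cyclic C2–O1 bond and the hydrogen-bonded C4 ketone are expected to survive at ambient pressure if the reaction is stopped at full conversion.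

## Compound list

1 | 1-(2,6-dihydroxy-4-methoxyphenyl)ethanone | COc1cc(O)c(C(C)=O)c(O)c1 | starting material
2 | potassium 3-acetyl-2,4-dihydroxy-6-methoxyphenyl sulfate | COc1cc(O)c(C(C)=O)c(O)c1OS(=O)(=O)[O-].[K+] | intermediate (not isolated)
3 | 1-(2,3,6-trihydroxy-4-methoxyphenyl)ethanone | COc1cc(O)c(C(C)=O)c(O)c1O | intermediate
4 | 1-(5-hydroxy-7-methoxy-2,2-diphenyl-1,3-benzodioxol-4-yl)ethanone | COc1cc(O)c(C(C)=O)c2OC(c3ccccc3)(c3ccccc3)Oc12 | intermediate
5 | 1-[7-methoxy-2,2-diphenyl-5-(triisopropylsilyloxy)-1,3-benzodioxol-4-yl]ethanone | COc1cc(O[Si](C(C)C)(C(C)C)C(C)C)c(C(C)=O)c2OC(c3ccccc3)(c3ccccc3)Oc12 | intermediate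
6 | 4,4,4-trifluoro-1-[7-methoxy-2,2-diphenyl-5-(triisopropylsilyloxy)-1,3-benzodioxol-4-yl]butane-1,3-dione | COc1cc(O[Si](C(C)C)(C(C)C)C(C)C)c(C(=O)CC(=O)C(F)(F)F)c2OC(c3ccccc3)(c3ccccc3)Oc12 | intermediate (not isolated)
7 | 2-diazo-1-[7-methoxy-2,2-diphenyl-5-(triisopropylsilyloxy)-1,3-benzodioxol-4-yl]ethanone | COc1cc(O[Si](C(C)C)(C(C)C)C(C)C)c(C(=O)C=[N+]=[N-])c2OC(c3ccccc3)(c3ccccc3)Oc12 | intermediate
8 | 3-hydroxy-4,5-dimethoxybenzaldehyde | COc1cc(C=O)cc(O)c1OC | starting material
9 | 3-(benzyloxy)-4,5-dimethoxybenzaldehyde | COc1cc(C=O)cc(OCc2ccccc2)c1OC | intermediate
10 | methanol | CO | starting material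
11 | (2R,3S)-3-[3-(benzyloxy)-4,5-dimethoxyphenyl]-3-hydroxy-2-methoxy-1-[7-methoxy-2,2-diphenyl-5-(triisopropylsilyloxy)-1,3-benzodioxol-4-yl]propan-1-one | COc1cc(O[Si](C(C)C)(C(C)C)C(C)C)c(c2OC(c3ccccc3)(c3ccccc3)Oc12)C(=O)[C@H](OC)[C@H](c1cc(OCc2ccccc2)c(OC)c(OC)c1)O | intermediate
12 | (2R,3S)-3-[3-(benzyloxy)-4,5-dimethoxyphenyl]-3-hydroxy-1-(5-hydroxy-7-methoxy-2,2-diphenyl-1,3-benzodioxol-4-yl)-2-methoxypropan-1-one | COc1cc(O)c(c2OC(c3ccccc3)(c3ccccc3)Oc12)C(=O)[C@H](OC)[C@H](c1cc(OCc2ccccc2)c(OC)c(OC)c1)O | intermediate
13 | (2R,3R)-2-[3-(benzyloxy)-4,5-dimethoxyphenyl]-5,6-(diphenylmethylenedioxy)-3,7-dimethoxychroman-4-one | COc1cc2c(c3OC(c4ccccc4)(c4ccccc4)Oc13)C(=O)[C@H](OC)[C@@H](c1cc(OCc3ccccc3)c(OC)c(OC)c1)O2 | intermediate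
14 | (2R,3R)-5,6-dihydroxy-2-(3-hydroxy-4,5-dimethoxyphenyl)-3,7-dimethoxychroman-4-one | COc1cc2c(c(O)c1O)C(=O)[C@H](OC)[C@@H](c1cc(O)c(OC)c(OC)c1)O2 | target

## Step count and least certain steps

Total step count: 9. Longest linear sequence: 8 steps (steps 1, 2, 3, 4, 6, 7, 8, 9); step 5 is the one-step side branch.

**Step 6 (key step).**
- Risk: proton transfer within the oxonium ylide or enol may outrun aldol capture, because the trioxygenated aldehyde 9 is a weak electrophile and a phosphoric acid activates aldehydes less strongly than imines.
- Risk: an ortho oxygen may attack the carbene despite the constraints built into 7.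
- Risk: syn or facial selectivity may be insufficient, since terminal diazoketones are the less explored substrates for this coupling.
- Fallback: the same two bonds are made in two separate operations. From 7, deliberate Rh2(OAc)4-catalysed O–H insertion into 10 used in excess should give 2-methoxy-1-[7-methoxy-2,2-diphenyl-5-(triisopropylsilyloxy)-1,3-benzodioxol-4-yl]ethanone F1. Its (Z)-boron enolate, formed with diisopinocampheylboron triflate and iPr2NEt at −78 °C, would add to 9 through a closed six-membered transition state to give the syn aldol. The isopinocampheyl ligands decide the face, and the antipode of the reagent is chosen by the same configurational assignment as for the acid. Oxidative work-up returns the route at 11.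

**Step 8.**
- Risk: the activated hydroxyl may be lost by elimination toward the conjugated α-methoxy enone.
- Risk: partial ionisation at the benzylic carbon (para-methoxy donor) may make inversion incomplete. A 2,3-cis by-product would have to be separated, since epimerising it would lead into the enantiomeric trans series.
- Fallback: activation is separated from ring closure. From 11, with the phenol still silylated, the carbinol is sulfonylated with retention (Ms2O, pyridine, −20 °C) to (1S,2R)-1-[3-(benzyloxy)-4,5-dimethoxyphenyl]-2-methoxy-3-[7-methoxy-2,2-diphenyl-5-(triisopropylsilyloxy)-1,3-benzodioxol-4-yl]-3-oxopropyl methanesulfonate F2. CsF in MeCN at 0 °C then removes the silyl group, and the phenoxide, formed next to the leaving group without phosphonium species or hydrazide base, should close ring C by SN2 with inversion. The route is rejoined at 13, bypassing 12.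

**Step 4.**
- Risk: the silyl group may migrate from the phenolic oxygen to the enolate oxygen, driven by release of the more stable phenoxide.
- Risk: C-acylation of the hindered enolate may be incomplete, after which the unmasked diketone could cyclise.
- Fallback: a sequence without any enolate. From 5, Riley oxidation of the acetyl group with SeO2 (dioxane–water, 90 °C) should give 2-[7-methoxy-2,2-diphenyl-5-(triisopropylsilyloxy)-1,3-benzodioxol-4-yl]-2-oxoacetaldehyde F3. Condensation with tosylhydrazide at the aldehyde carbon gives N'-[(1E)-2-[7-methoxy-2,2-diphenyl-5-(triisopropylsilyloxy)-1,3-benzodioxol-4-yl]-2-oxoethylidene]-4-methylbenzenesulfonohydrazide F4. With Et3N in CH2Cl2 this loses sulfinate (Bamford–Stevens-type diazo formation) and returns the route at 7.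

**Step 1.**
- Risk: low conversion, and further oxidation of the product under alkaline persulfate, because the new hydroxyl creates a para-hydroquinone on an already electron-rich ring.
- Fallback: the oxygen is introduced through a formyl group. From 1, Duff formylation (hexamethylenetetramine, CF3CO2H, then aqueous acid) at the same ring position should give 3-acetyl-2,4-dihydroxy-6-methoxybenzaldehyde F5. Dakin oxidation of this ortho-hydroxybenzaldehyde (H2O2, aq. NaOH, 0 °C, N2; the aldehyde reacts far faster than the ketone) and hydrolysis of the aryl formate return the route at 3.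

## Further compounds

F1 | step 6 | 2-methoxy-1-[7-methoxy-2,2-diphenyl-5-(triisopropylsilyloxy)-1,3-benzodioxol-4-yl]ethanone | COCC(=O)c1c(O[Si](C(C)C)(C(C)C)C(C)C)cc(OC)c2OC(c3ccccc3)(c3ccccc3)Oc12
F2 | step 8 | (1S,2R)-1-[3-(benzyloxy)-4,5-dimethoxyphenyl]-2-methoxy-3-[7-methoxy-2,2-diphenyl-5-(triisopropylsilyloxy)-1,3-benzodioxol-4-yl]-3-oxopropyl methanesulfonate | COc1cc(O[Si](C(C)C)(C(C)C)C(C)C)c(c2OC(c3ccccc3)(c3ccccc3)Oc12)C(=O)[C@H](OC)[C@H](c1cc(OCc2ccccc2)c(OC)c(OC)c1)OS(C)(=O)=O
F3 | step 4 | 2-[7-methoxy-2,2-diphenyl-5-(triisopropylsilyloxy)-1,3-benzodioxol-4-yl]-2-oxoacetaldehyde | O=CC(=O)c1c(O[Si](C(C)C)(C(C)C)C(C)C)cc(OC)c2OC(c3ccccc3)(c3ccccc3)Oc12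
F4 | step 4 | N'-[(1E)-2-[7-methoxy-2,2-diphenyl-5-(triisopropylsilyloxy)-1,3-benzodioxol-4-yl]-2-oxoethylidene]-4-methylbenzenesulfonohydrazide | Cc1ccc(cc1)S(=O)(=O)N/N=C/C(=O)c1c(O[Si](C(C)C)(C(C)C)C(C)C)cc(OC)c2OC(c3ccccc3)(c3ccccc3)Oc12
F5 | step 1 | 3-acetyl-2,4-dihydroxy-6-methoxybenzaldehyde | COc1cc(O)c(C(C)=O)c(O)c1C=O
A1 | alternative 1 | 2,3-trans-5,6-bis(benzyloxy)-2-[3-(benzyloxy)-4,5-dimethoxyphenyl]-4,7-dimethoxy-3-(4,4,5,5-tetramethyl-1,3,2-dioxaborolan-2-yl)chroman (C2 and C3 as in the target, both C4 epimers) | COc1cc2c(c(OCc3ccccc3)c1OCc1ccccc1)C(OC)[C@H](B1OC(C)(C)C(C)(C)O1)[C@@H](c1cc(OCc3ccccc3)c(OC)c(OC)c1)O2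
A2 | alternative 1 | 2,3-bis(benzyloxy)-6-hydroxy-4-methoxybenzaldehyde | COc1cc(O)c(C=O)c(OCc2ccccc2)c1OCc1ccccc1
A3 | alternative 1 | 2-{(E)-2-[3-(benzyloxy)-4,5-dimethoxyphenyl]ethenyl}-4,4,5,5-tetramethyl-1,3,2-dioxaborolane | COc1cc(/C=C/B2OC(C)(C)C(C)(C)O2)cc(OCc2ccccc2)c1OC
A4 | alternative 2 | (2R,3R)-2-[3,4-dimethoxy-5-(methoxymethoxy)phenyl]-3-hydroxy-7-methoxy-5,6-bis(methoxymethoxy)chroman-4-one | COc1cc2c(c(OCOC)c1OCOC)C(=O)[C@H](O)[C@@H](c1cc(OCOC)c(OC)c(OC)c1)O2
A5 | alternative 2 | 2-[2-formyl-5-methoxy-3,4-bis(methoxymethoxy)phenoxy]-2-[3,4-dimethoxy-5-(methoxymethoxy)phenyl]acetaldehyde (racemic) | COc1cc(OC(C=O)c2cc(OCOC)c(OC)c(OC)c2)c(C=O)c(OCOC)c1OCOC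
A6 | alternative 3 | (2S)-2-[3-(benzyloxy)-4,5-dimethoxyphenyl]-5,6-(diphenylmethylenedioxy)-7-methoxychroman-4-one | COc1cc2c(c3OC(c4ccccc4)(c4ccccc4)Oc13)C(=O)C[C@@H](c1cc(OCc3ccccc3)c(OC)c(OC)c1)O2
A7 | alternative 3 | 1-{5-[3-(benzyloxy)-4,5-dimethoxybenzyloxy]-7-methoxy-2,2-diphenyl-1,3-benzodioxol-4-yl}-2-diazoethanone | COc1cc(OCc2cc(OCc3ccccc3)c(OC)c(OC)c2)c(C(=O)C=[N+]=[N-])c2OC(c3ccccc3)(c3ccccc3)Oc12
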